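For larch the ratio of the charges is 40.6, for maple 18.8: this charge ratio, free monomer charged per initiator charged, is the chain length if each initiator begins one chain and each free monomer ends up in a chain.

| setting | noon | midnight | larch | maple |
|---|---|---|---|---|
| free monomer | 4.2 mM (fed, over 30 s) | 10 mM (fed, over 30 s) | 13 mM (fed, over 30 s) | 6.0 mM (fed, over 30 s) |
| initiator | 0.32 mM | 0.32 mM | 0.32 mM | 0.32 mM |
| remark | run made earlier; the fed solution adds 0.25 times the starting volume | run made earlier; the fed solution adds 0.25 times the starting volume | the fed solution adds 0.25 times the starting volume | the fed solution adds 0.25 times the starting volume |
| time |  |  | 10 min | 10 min |

- noon (time / min: monomer in chains / %, free monomer / %): 0.333: 0, 67; 1.00: 8, 98; 2.00: 22, 74; 2.50: 36, 67; 4.00: 58, 44; 5.00: 67, 31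
- midnight (time / min: monomer in chains / %, free monomer / %): 0.417: 3, 81; 0.667: 1, 97; 1.00: 14, 87; 2.00: 36, 62; 3.00: 63, 38; 5.00: 86, 17

(standard deviation of a reading: 2 percentage points)

- every charge counts on the volume at the start, and the solution that is fed holds the whole dose
- the average divides the monomer in chains by the number of chains begun, living and dead together
- the earlier runs were read with a standard deviation of 2 percentage points
- the earlier runs do not show the number of chains; that part of a forecast is a guess
- percentages count the whole charge, also what has not yet gone in

- which of the two ends with the longer chains by the average number of monomer units in a chain (chains begun, living or dead) ("neither" if they lie within 10 %) (larch / maple / neither)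
- average number of monomer units in a chain (chains begun, living or dead) at the end, larch
- average number of monomer units in a chain (chains begun, living or dead) at the end, maple

Two chemists dispute what stands beside the charge ratio. The first holds that each initiator begins its chain at the outset, so the length is the charge ratio itself, and two runs with equal initiator charges should lose free monomer at one rate.

The second reads the late fall of free monomer as pseudo-first-order, with a constant that follows the concentration of growing chains. Noon, from 2.50 min to 5.00 min, reads 0.308 min⁻¹. Midnight, from 2.00 min to 5.00 min, reads 0.431 min⁻¹, which is faster, on the same initiator charge. So the second says chains begin through free monomer, part of the initiator stays unreacted, and the length is the charge ratio times the fraction of free monomer reacted, divided by the fraction of initiator reacted.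

I side with the second. Between these two runs the constant read goes as the monomer charge to the power 0.387. If the reacted initiator fraction scales likewise, and free monomer reacts to a like fraction in both flasks, my estimate is that larch uses 1.35 times the initiator fraction of maple, and its chains come out 1.61 times as long, beyond the margin, so I expect larch to be longer. The lengths themselves rest on a count of chains that the runs do not show.

The forecast gives 52 for larch and 30 for maple, a ratio of 1.73 against my 1.61, on the grounds of “slow initiation by monomer, with chains then growing quickly”.

The flask gives 48.3 for larch and 27.0 for maple, so larch is longer, and larch stands above its charge ratio, as maple does above its own.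

    living end → dead end (k = 0.00180 s⁻¹)
    free monomer + initiator → living end + monomer in chains (k = 1.10 L mol⁻¹ s⁻¹)
    free monomer + living end → monomer in chains + living end, rate k3*[living end]*[free monomer] (k = 57.0 L mol⁻¹ s⁻¹)

Larch at 10.0 min keeps 17 % of its initiator and 1.8 % of its free monomer, and the charge ratio times 1.19 gives 48.3. The neighbour of larch with 0.80 mM of initiator has a charge ratio of 16.2 and keeps 39 % of its initiator, which gives 26.5; its simulated length is 26.5. With the free monomer reacted, the first chemist's length comes within 10 % where the initiator left lies under 9.09 % of its charge, and larch lies outside that. Larch has not quite come to rest: by 100 min free monomer falls to 0.0811 %, initiator to 15.7 %, and the length moves from 48.3 to 48.1.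

The runs were generated by integration for substances that don't exist; scatter was added.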